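**Strategy.** The target is cut at both C3–C4 bonds. The C3–C3' bond that joins the two pyranone rings (ring C of each flavanone half), with each C3 flanked by C4 and by a C2 carrying O1 and the anisyl ring, is read as the two carbons of an alkyne. One ruthenium-catalysed ene–yne–ene ring-closing metathesis then forms C3=C4 and C3'=C4' and closes both pyran rings in a single operation. Its substrate is the twofold-symmetric bis(aryl) ether of (1S,4S)-1,4-bis(4-methoxyphenyl)but-2-yne-1,4-diol, each aryl being a 3,5-bis(benzyloxy)-2-vinylphenyl group. The carbinol carbons already hold the C2 configuration, which later steers hydroboration to the cis C2/C3 relationship.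

Key step: step 9

Remarks on the chemistry:
- The target SMILES encodes the 2,3-cis,2',3'-cis isomer (2R,3R,2'R,3'R). The same spatial arrangement at the carbinol carbon carries the letter S in 7 and 11–14, because there the alkynyl or alkenyl carbon outranks anisyl.
- In steps 3, 4, 5, 8, 10, 11 and 12 the same reaction takes place at two equivalent sites in one operation; the half-reacted species is not listed as a separate compound.

**Step 1**
Reactants: 1 4-methoxybenzaldehyde; 2 ethynylmagnesium bromide
Product: 3 rac-1-(4-methoxyphenyl)prop-2-yn-1-ol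
Conditions: 2 (1.2 equiv, 0.5 M in THF), THF, 0 °C → rt; aq NH4Cl
Reagents that add atoms: none
Why: Grignard 1,2-addition of the acetylide to the aryl aldehyde gives the secondary propargylic alcohol; the carbinol centre forms without control, which is harmless because step 3 removes it.

**Step 2**
Reactants: 3 rac-1-(4-methoxyphenyl)prop-2-yn-1-ol; 1 4-methoxybenzaldehyde
Product: 5 1,4-bis(4-methoxyphenyl)but-2-yne-1,4-diol (racemic/meso mixture), via dilithiated propargylic alcohol 4 (not isolated)
Conditions: n-BuLi (2.1 equiv), THF, −78 → −20 °C; then 1 (1.05 equiv), −78 °C → rt; aq NH4Cl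
Reagents that add atoms: none
Why: Deprotonation of the hydroxyl and then of the acetylenic C–H gives the alkoxide–acetylide dianion, whose carbon terminus undergoes acetylide 1,2-addition to the aldehyde; both diastereomers of the diol are acceptable because step 3 converges them.

**Step 3**
Reactants: 5 1,4-bis(4-methoxyphenyl)but-2-yne-1,4-diol (racemic/meso mixture)
Product: 6 1,4-bis(4-methoxyphenyl)but-2-yne-1,4-dione
Conditions: activated MnO2 (excess), CH2Cl2, rt; filtration
Reagents that add atoms: none
Why: MnO2 oxidation of the doubly activated (benzylic and propargylic) secondary alcohols is selective and neutral, both diastereomers converge on the achiral ynedione, and filtration spares this electrophilic product from aqueous base.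

**Step 4**
Reactants: 6 1,4-bis(4-methoxyphenyl)but-2-yne-1,4-dione
Product: 7 (1S,4S)-1,4-bis(4-methoxyphenyl)but-2-yne-1,4-diol
Conditions: (S)-Me-CBS [(S)-1-methyl-3,3-diphenyltetrahydro-1H,3H-pyrrolo[1,2-c][1,3,2]oxazaborole] (1.0 equiv, recoverable), BH3·SMe2 (2.4 equiv), THF, −30 °C, slow addition of 6; MeOH quench; recrystallisation
Reagents that add atoms: none
Why: Corey–Bakshi–Shibata reduction, established for conjugated ynones: each ketone binds the ring boron with the bulky anisyl group away from the B-methyl group and the rod-like alkynyl arm in the small-group position, so the (S)-oxazaborolidine should deliver hydride to the face that gives the S carbinol, and because the two reductions are independent a mismatched event ends up as the separable meso diol, which raises the enantiopurity of the S,S diol.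

**Step 5**
Reactants: 8 2,4,6-trifluorobenzaldehyde; 9 benzyl alcohol
Product: 10 2-fluoro-4,6-bis(benzyloxy)benzaldehyde
Conditions: 9 (2.05 equiv), Cs2CO3 (2.2 equiv), DMF, 0 → 50 °C, stopped at the disubstituted stage
Reagents that add atoms: none
Why: Nucleophilic aromatic substitution (addition–elimination) activated by the formyl group: in the dissociating solvent the first benzyloxide should enter para and the second at one of the two equivalent ortho fluorines, each alkoxy group lowers the reactivity so the third fluoride survives, and the weak carbonate base keeps the alkoxide concentration low so that hydride transfer to the aldehyde does not compete.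

**Step 6**
Reactants: 7 (1S,4S)-1,4-bis(4-methoxyphenyl)but-2-yne-1,4-diol; 10 2-fluoro-4,6-bis(benzyloxy)benzaldehyde
Product: 11 2-{[(1S,4S)-4-hydroxy-1,4-bis(4-methoxyphenyl)but-2-yn-1-yl]oxy}-4,6-bis(benzyloxy)benzaldehyde
Conditions: 7 (1.5 equiv), KN(SiMe3)2 (1.0 equiv), THF, −40 °C; then 10 (1.0 equiv), THF–DMF, −40 → 0 °C; excess 7 recovered
Reagents that add atoms: none
Why: Nucleophilic aromatic substitution through a Meisenheimer adduct of the mono-potassium alkoxide at the fluorine-bearing carbon ortho to the formyl group; the carbinol C–O bond is never broken, so the S centre is carried over with retention, the excess of diol over base and fluoride favours single arylation, and any doubly arylated material is simply compound 12 and is carried forward.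

**Step 7**
Reactants: 11 2-{[(1S,4S)-4-hydroxy-1,4-bis(4-methoxyphenyl)but-2-yn-1-yl]oxy}-4,6-bis(benzyloxy)benzaldehyde; 10 2-fluoro-4,6-bis(benzyloxy)benzaldehyde
Product: 12 2,2'-{[(1S,4S)-1,4-bis(4-methoxyphenyl)but-2-yne-1,4-diyl]bis(oxy)}bis[4,6-bis(benzyloxy)benzaldehyde]
Conditions: NaH (1.05 equiv), THF, 0 °C; then 10 (1.2 equiv), DMF, 0 °C → rt
Reagents that add atoms: none
Why: The same nucleophilic aromatic substitution at the remaining hydroxyl, again with retention at the carbinol carbon; a hydride base is used because 11 already carries a formyl group that a silylamide could attack, and one equivalent of base with mild temperature limits alkoxide-to-aldehyde hydride transfer and propargyl–allenyl isomerisation.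

**Step 8**
Reactants: 12 2,2'-{[(1S,4S)-1,4-bis(4-methoxyphenyl)but-2-yne-1,4-diyl]bis(oxy)}bis[4,6-bis(benzyloxy)benzaldehyde]
Product: 13 1,1'-{[(1S,4S)-1,4-bis(4-methoxyphenyl)but-2-yne-1,4-diyl]bis(oxy)}bis[3,5-bis(benzyloxy)-2-ethenylbenzene]
Conditions: Ph3PCH3Br (3.0 equiv), KN(SiMe3)2 (2.8 equiv), THF, 0 °C; then 12, −20 °C → rt
Reagents that add atoms: methyltriphenylphosphonium bromide, C[P+](c1ccccc1)(c1ccccc1)c1ccccc1.[Br-]
Why: Wittig methylenation of the two electron-rich aryl aldehydes; the ylide is kept slightly short of the phosphonium salt so that no free amide base remains, and it is too weakly basic to deprotonate the propargylic ether C–H, so both S centres survive.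

**Step 9**
Reactants: 13 1,1'-{[(1S,4S)-1,4-bis(4-methoxyphenyl)but-2-yne-1,4-diyl]bis(oxy)}bis[3,5-bis(benzyloxy)-2-ethenylbenzene]
Product: 14 (2S,2'S)-5,5',7,7'-tetrakis(benzyloxy)-2,2'-bis(4-methoxyphenyl)-2H,2'H-3,3'-bichromene
Conditions: second-generation Hoveyda–Grubbs catalyst RuCl2(H2IMes)(=CH-C6H4-2-OiPr) (10 mol %), ethylene (1 atm), toluene (0.005 M), 80 °C, dark
Reagents that add atoms: none
Why: Tandem ring-closing enyne metathesis: a ruthenium arylmethylidene formed at one vinyl group adds across the alkyne through a ruthenacyclobutene that opens to a vinylcarbene on the distal alkyne carbon, and this carbene undergoes ring-closing metathesis with the second vinyl group, giving 14 and ruthenium methylidene with ethylene as the only by-product. The closest known reactions are ene–yne–ene cascades of bis(allyl) ethers of but-2-yne-1,4-diols to 3,3'-bi(2,5-dihydrofurans) and enyne ring closures of 2-vinylphenyl propargyl ethers to 2H-chromenes. The first pyran ring (O1, C2, C3, C4, C4a, C8a) closes in the exo mode by C4–C3 bond formation with ruthenium left on C3' outside the ring; the second six-membered ring closes by ordinary alkylidene–olefin ring-closing metathesis that forms C3'=C4'. No stereocentre is created, and the two C2 centres are untouched under these neutral conditions (light is excluded to avoid photochemical opening of the 2H-chromene rings). The selectivity needed is intramolecular relay in preference to cross-metathesis or stalling at the half-cyclised stage: high dilution favours ring closure, the short propargylic ether tether holds the alkyne next to each carbene, and under ethylene the methylidene can alternatively enter at the alkyne, a pathway that converges on the same diene and eases the burden of initiating at the 2,6-disubstituted styrene.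

**Step 10**
Reactants: 14 (2S,2'S)-5,5',7,7'-tetrakis(benzyloxy)-2,2'-bis(4-methoxyphenyl)-2H,2'H-3,3'-bichromene
Product: 16 (2R,2'R,3S,3'S,4S,4'S)-5,5',7,7'-tetrakis(benzyloxy)-2,2'-bis(4-methoxyphenyl)-[3,3'-bichromane]-4,4'-diol, via 4,4'-bis(boranyl) adduct 15 (not isolated)
Conditions: BH3·THF (8 equiv), THF, 0 °C → rt, 14 added slowly to the borane; then 3 M NaOH, 30% H2O2, 0 °C → rt
Reagents that add atoms: hydrogen peroxide, OO
Why: Brown hydroboration–oxidation: borane adds syn across each trisubstituted styrene-type C3=C4 bond with boron at the less substituted benzylic C4 and hydrogen at C3 from the face opposite the C2 anisyl group (held pseudoaxial by A(1,2) strain with the C3 substituent), which should set C3 and C3' cis to their C2 aryl groups, alkaline peroxide then replaces boron by hydroxyl with retention, and excess borane with inverse addition disfavours intramolecular hydroboration of the second ring.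

**Step 11**
Reactants: 16 (2R,2'R,3S,3'S,4S,4'S)-5,5',7,7'-tetrakis(benzyloxy)-2,2'-bis(4-methoxyphenyl)-[3,3'-bichromane]-4,4'-diol
Product: 17 (2R,2'R,3R,3'R)-5,5',7,7'-tetrakis(benzyloxy)-2,2'-bis(4-methoxyphenyl)-[3,3'-bichromane]-4,4'-dione
Conditions: Dess–Martin periodinane (3 equiv), NaHCO3, CH2Cl2, 0 °C → rt
Reagents that add atoms: none
Why: Dess–Martin oxidation of the two secondary benzylic alcohols under buffered, non-basic conditions removes the C4 stereocentres without enolising the new ketones, so the kinetically set cis C2/C3 relationship is preserved.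

**Step 12**
Reactants: 17 (2R,2'R,3R,3'R)-5,5',7,7'-tetrakis(benzyloxy)-2,2'-bis(4-methoxyphenyl)-[3,3'-bichromane]-4,4'-dione
Product: 18 (2R,2'R,3R,3'R)-5,5',7,7'-tetrahydroxy-2,2'-bis(4-methoxyphenyl)-[3,3'-bichromane]-4,4'-dione (target, 2,3-cis in both halves)
Conditions: H2 (1 atm), 10% Pd/C, EtOAc–MeOH, rt
Reagents that add atoms: none
Why: Catalytic hydrogenolysis cleaves the four benzyl aryl ethers under neutral conditions, so the epimerisable C3 centres are not disturbed, while the cyclic C2–O1 ether of a flavanone, the hydrogen-bonded aryl ketone and the aryl methyl ethers are normally retained under these mild conditions.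

**Compound list**

1 | 4-methoxybenzaldehyde | COc1ccc(C=O)cc1 | starting material
2 | ethynylmagnesium bromide | C#C[Mg]Br | starting material
3 | rac-1-(4-methoxyphenyl)prop-2-yn-1-ol | COc1ccc(C(O)C#C)cc1 | intermediate
4 | dilithiated propargylic alcohol (lithium alkoxide and lithium acetylide of 3) | COc1ccc(C(O[Li])C#C[Li])cc1 | intermediate
5 | 1,4-bis(4-methoxyphenyl)but-2-yne-1,4-diol (racemic/meso mixture) | COc1ccc(C(O)C#CC(O)c2ccc(OC)cc2)cc1 | intermediate
6 | 1,4-bis(4-methoxyphenyl)but-2-yne-1,4-dione | COc1ccc(C(=O)C#CC(=O)c2ccc(OC)cc2)cc1 | intermediate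
7 | (1S,4S)-1,4-bis(4-methoxyphenyl)but-2-yne-1,4-diol | COc1ccc([C@H](O)C#C[C@@H](O)c2ccc(OC)cc2)cc1 | intermediate
8 | 2,4,6-trifluorobenzaldehyde | O=Cc1c(F)cc(F)cc1F | starting material
9 | benzyl alcohol | OCc1ccccc1 | starting material
10 | 2-fluoro-4,6-bis(benzyloxy)benzaldehyde | O=Cc1c(F)cc(OCc2ccccc2)cc1OCc1ccccc1 | intermediate
11 | 2-{[(1S,4S)-4-hydroxy-1,4-bis(4-methoxyphenyl)but-2-yn-1-yl]oxy}-4,6-bis(benzyloxy)benzaldehyde | COc1ccc([C@H](Oc2cc(OCc3ccccc3)cc(OCc3ccccc3)c2C=O)C#C[C@@H](O)c2ccc(OC)cc2)cc1 | intermediate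
12 | 2,2'-{[(1S,4S)-1,4-bis(4-methoxyphenyl)but-2-yne-1,4-diyl]bis(oxy)}bis[4,6-bis(benzyloxy)benzaldehyde] | COc1ccc([C@H](Oc2cc(OCc3ccccc3)cc(OCc3ccccc3)c2C=O)C#C[C@@H](Oc2cc(OCc3ccccc3)cc(OCc3ccccc3)c2C=O)c2ccc(OC)cc2)cc1 | intermediate
13 | 1,1'-{[(1S,4S)-1,4-bis(4-methoxyphenyl)but-2-yne-1,4-diyl]bis(oxy)}bis[3,5-bis(benzyloxy)-2-ethenylbenzene] | COc1ccc([C@H](Oc2cc(OCc3ccccc3)cc(OCc3ccccc3)c2C=C)C#C[C@@H](Oc2cc(OCc3ccccc3)cc(OCc3ccccc3)c2C=C)c2ccc(OC)cc2)cc1 | intermediate
14 | (2S,2'S)-5,5',7,7'-tetrakis(benzyloxy)-2,2'-bis(4-methoxyphenyl)-2H,2'H-3,3'-bichromene | COc1ccc([C@@H]2Oc3cc(OCc4ccccc4)cc(OCc4ccccc4)c3C=C2C2=Cc3c(OCc4ccccc4)cc(OCc4ccccc4)cc3O[C@H]2c2ccc(OC)cc2)cc1 | intermediate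
15 | 4,4'-bis(boranyl) adduct of 14 (boron at C4 and C4', configuration as in 16) | COc1ccc([C@@H]2Oc3cc(OCc4ccccc4)cc(OCc4ccccc4)c3[C@@H](B)[C@@H]2[C@H]2[C@H](B)c3c(OCc4ccccc4)cc(OCc4ccccc4)cc3O[C@H]2c2ccc(OC)cc2)cc1 | intermediate
16 | (2R,2'R,3S,3'S,4S,4'S)-5,5',7,7'-tetrakis(benzyloxy)-2,2'-bis(4-methoxyphenyl)-[3,3'-bichromane]-4,4'-diol | COc1ccc([C@@H]2Oc3cc(OCc4ccccc4)cc(OCc4ccccc4)c3[C@@H](O)[C@@H]2[C@H]2[C@H](O)c3c(OCc4ccccc4)cc(OCc4ccccc4)cc3O[C@H]2c2ccc(OC)cc2)cc1 | intermediate
17 | (2R,2'R,3R,3'R)-5,5',7,7'-tetrakis(benzyloxy)-2,2'-bis(4-methoxyphenyl)-[3,3'-bichromane]-4,4'-dione | COc1ccc([C@@H]2Oc3cc(OCc4ccccc4)cc(OCc4ccccc4)c3C(=O)[C@@H]2[C@H]2C(=O)c3c(OCc4ccccc4)cc(OCc4ccccc4)cc3O[C@H]2c2ccc(OC)cc2)cc1 | intermediate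
18 | (2R,2'R,3R,3'R)-5,5',7,7'-tetrahydroxy-2,2'-bis(4-methoxyphenyl)-[3,3'-bichromane]-4,4'-dione | COc1ccc([C@@H]2Oc3cc(O)cc(O)c3C(=O)[C@@H]2[C@H]2C(=O)c3c(O)cc(O)cc3O[C@H]2c2ccc(OC)cc2)cc1 | target

**Step count.** Total: 12 steps. Longest linear sequence: 11 steps (steps 1, 2, 3, 4, 6, 7, 8, 9, 10, 11, 12 from 4-methoxybenzaldehyde); the aryl fluoride 10 is made in one step (step 5) and enters at steps 6 and 7.

**Steps most likely to fail**

Step 9. The catalyst may fail to load onto the 2,6-disubstituted styrenes, or be parked as a chelated 2-alkoxybenzylidene, so that substrate is returned or the cascade stalls after one ring. The fallback delivers the carbene by relay ring-closing metathesis. It sets out from dialdehyde 12. In place of step 8, a double Wittig reaction with the ylide from hex-5-en-1-yltriphenylphosphonium bromide and KN(SiMe3)2 should give the bis(hepta-1,6-dien-1-yl) relay substrate F1. With the second-generation Hoveyda–Grubbs catalyst in dilute toluene, ruthenium loads on the unhindered terminal alkene and expels cyclopentene, which places it on the benzylic carbon without an intermolecular encounter with the hindered styrene. The same alkyne relay follows, and the route is rejoined at bichromene 14.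

Step 6 (and step 7, which is the same reaction at the second hydroxyl). Substitution at the electron-rich fluoroarene may be slow, which would allow hydride transfer from the alkoxide to the aldehyde or base-induced propargyl–allenyl isomerisation with loss of configuration. The fallback reverses the polarity and uses a Mitsunobu etherification. It sets out from ynedione 6, which is reduced as in step 4 but with (R)-Me-CBS to (1R,4R)-1,4-bis(4-methoxyphenyl)but-2-yne-1,4-diol F2. F2 is coupled with two equivalents of 2,4-bis(benzyloxy)-6-hydroxybenzaldehyde F3 (commercial; otherwise from 2,4,6-trihydroxybenzaldehyde, benzyl bromide and K2CO3) under PPh3/DIAD in toluene at 0 °C. Substitution with inversion at both carbinol carbons should give dialdehyde 12, where the route is rejoined.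

Step 10. Boron may be delivered to C3 or across the diene, the first borane may hydroborate the second ring intramolecularly, or facial control in the second ring may be poor. The fallback replaces hydroboration by hydrogenation followed by benzylic C–H oxidation. It sets out from bichromene 14. Hydrogenation of both trisubstituted alkenes with Crabtree's catalyst [Ir(cod)(PCy3)(py)]PF6 under H2 in CH2Cl2 should add hydrogen anti to the C2 anisyl groups and leave the benzyl ethers intact, giving the 2,3-cis,2',3'-cis (2R,2'R,3R,3'R)-5,5',7,7'-tetrakis(benzyloxy)-2,2'-bis(4-methoxyphenyl)-3,3'-bichromane F4. The C4 and C4' methylene groups, benzylic to the 5,7-dioxygenated rings, are then oxidised with DDQ in wet CH2Cl2 to the 4,4'-diol of unassigned C4 configuration F5. Oxidation of F5 with the reagent of step 11 gives diketone 17, where the route is rejoined.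

**Further compounds**

F1 | step 9 | 1,1'-{[(1S,4S)-1,4-bis(4-methoxyphenyl)but-2-yne-1,4-diyl]bis(oxy)}bis[3,5-bis(benzyloxy)-2-(hepta-1,6-dien-1-yl)benzene] | COc1ccc([C@H](Oc2cc(OCc3ccccc3)cc(OCc3ccccc3)c2C=CCCCC=C)C#C[C@@H](Oc2cc(OCc3ccccc3)cc(OCc3ccccc3)c2C=CCCCC=C)c2ccc(OC)cc2)cc1
F2 | step 6 | (1R,4R)-1,4-bis(4-methoxyphenyl)but-2-yne-1,4-diol | COc1ccc([C@@H](O)C#C[C@H](O)c2ccc(OC)cc2)cc1
F3 | step 6 | 2,4-bis(benzyloxy)-6-hydroxybenzaldehyde | O=Cc1c(O)cc(OCc2ccccc2)cc1OCc1ccccc1
F4 | step 10 | (2R,2'R,3R,3'R)-5,5',7,7'-tetrakis(benzyloxy)-2,2'-bis(4-methoxyphenyl)-3,3'-bichromane | COc1ccc([C@@H]2Oc3cc(OCc4ccccc4)cc(OCc4ccccc4)c3C[C@@H]2[C@H]2Cc3c(OCc4ccccc4)cc(OCc4ccccc4)cc3O[C@H]2c2ccc(OC)cc2)cc1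
F5 | step 10 | (2R,2'R,3S,3'S)-5,5',7,7'-tetrakis(benzyloxy)-2,2'-bis(4-methoxyphenyl)-[3,3'-bichromane]-4,4'-diol, C4 and C4' unassigned | COc1ccc([C@@H]2Oc3cc(OCc4ccccc4)cc(OCc4ccccc4)c3C(O)[C@@H]2[C@H]2C(O)c3c(OCc4ccccc4)cc(OCc4ccccc4)cc3O[C@H]2c2ccc(OC)cc2)cc1
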